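**Plan**
- **Feature:** the target is one cyclohexene ring, C1(OBz)–C2=C3–C4(OBz)–C5(OH)–C6(OH)(C7H2OH). Its cis C4–O/C5–O pair beside the C2=C3 alkene is the imprint of an arene cis-dihydrodiol, and C3 can carry a bromine that is later exchanged for hydrogen.
- **Cuts, in retrosynthetic order:** the O4–benzoyl ester; C3–H back to C3–Br; C6–O and C7–O (osmylation of C6=C7); C6=C7 (methylenation of a C6 ketone); C1–OBz (benzoate opening of a C1/C6 epoxide); finally C4–O and C5–O back to bromobenzene.
- **Forward order:** no ring is built, because the benzene ring is dearomatised in step 1 and remains the only carbocycle. O1 is attached in step 4, the branch carbon C7 in step 6, O6/O7 in step 7 and the second benzoate in step 11.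
- **Stereochemistry:** the enzyme sets C4 and C5. Their acetonide sends the peracid to the opposite face, SN2 opening puts O1 back on the acetonide face, and osmylation anti to O1 and O5 sets C6.
- **Site selection:** a di-tert-butylsilylene bridge across O5/O7 singles out O4 for benzoylation. It is removed last with acidic fluoride so that no benzoate can migrate.

Key step: step 1

Remark: target numbering is used for every intermediate and the CIP descriptors refer to it. β is the ring face bearing O4 and O5, α is the other face. The recombinant strain is taken as an accessible biocatalyst.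

Step 1
Reactants: 1 bromobenzene
Product: 2 (1S,2S)-3-bromocyclohexa-3,5-diene-1,2-diol (target numbering: C3–Br, 4β-OH, 5β-OH, alkenes C2=C3 and C6=C1)
Conditions: E. coli JM109 (pDTG601) whole cells (toluene dioxygenase, IPTG-induced), glucose-fed mineral salts medium, air, pH 7, 30–35 °C; EtOAc extraction
Reagents that add atoms: dioxygen, O=O
Why: Toluene dioxygenase, a Rieske-type non-heme iron oxygenase, holds the arene above its mononuclear iron site, reduces bound O2 with two electrons passed on from NADH and transfers both oxygen atoms to one face of the ring bond next to C–Br, so that C4–O and C5–O form cis in a single event and the aromatic sextet is lost. The closest known reaction type is the preparative whole-cell cis-dihydroxylation of monohalobenzenes by the same enzyme. No ring closes: the benzene ring simply becomes the cyclohexadiene that persists as the only carbocycle of 15. Both new stereocentres, C4 and C5 (each S in 2, R in 15 only because CIP priorities change), are controlled by the chiral binding pocket, which fixes the bromine in one orientation and thereby selects one of the two enantiotopic ortho/meta bonds and one face of an achiral substrate. The step needs regioselectivity for the 2,3-bond over the 3,4-bond and a halt at the diol stage: the bromine as anchoring substituent secures the first, and the host strain, which carries no diol dehydrogenase, secures the second by preventing rearomatisation to the catechol. The sense of induction places bromine on C3 when O4 and O5 have the configuration of 15, as checked atom by atom against the target.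

Step 2
Reactants: 2 (1S,2S)-3-bromocyclohexa-3,5-diene-1,2-diol
Product: 3 (3aS,7aS)-4-bromo-2,2-dimethyl-3a,7a-dihydro-1,3-benzodioxole (4β,5β-acetonide)
Conditions: Me2C(OMe)2, p-TsOH·H2O (cat.), CH2Cl2, 0 °C → rt; used at once
Reagents that add atoms: 2,2-dimethoxypropane, COC(C)(C)OC
Why: Acid-catalysed transketalisation (acetonide formation) ties the cis O4/O5 pair into a dioxolane without touching C4 or C5, which blocks dehydration to a bromophenol and makes the β face the hindered face for all later additions.

Step 3
Reactants: 3 (3aS,7aS)-4-bromo-2,2-dimethyl-3a,7a-dihydro-1,3-benzodioxole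
Product: 4 (3aS,5aR,6aR,6bS)-4-bromo-2,2-dimethyl-3a,5a,6a,6b-tetrahydrooxireno[2,3-e][1,3]benzodioxole (1α,6α-epoxide, anti to the acetonide)
Conditions: mCPBA (1.1 equiv), CH2Cl2, 0 °C → rt
Reagents that add atoms: 3-chloroperoxybenzoic acid, O=C(OO)c1cccc(Cl)c1
Why: Prilezhaev epoxidation takes the electron-richer, bromine-free C6=C1 alkene (C2=C3 is deactivated by the halogen) from the α face opposite the dioxolane, so both new C–O bonds at C1 and C6 are α, as is general for this class of diene acetonides.

Step 4
Reactants: 4 the 1α,6α-epoxide; 5 benzoic acid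
Product: 6 (1S,4S,5S,6R)-3-bromo-6-hydroxy-4,5-(isopropylidenedioxy)cyclohex-2-en-1-yl benzoate (1β-OBz, 6α-OH)
Conditions: PhCO2H (2 equiv), Bu4N(O2CPh) (0.2 equiv), MeCN, 60–70 °C
Reagents that add atoms: benzoic acid (5), O=C(O)c1ccccc1; tetrabutylammonium benzoate (catalyst, carries the same benzoate), CCCC[N+](CCCC)(CCCC)CCCC.[O-]C(=O)c1ccccc1
Why: In this carboxylate-catalysed SN2 opening of a vinyl oxirane, benzoate attacks the allylic and less crowded C1 from the β face with inversion (trans-diaxial opening, the site also chosen by azide, hydroxide and alcohol nucleophiles in such epoxides), which sets C1 as S with O1 β, while the excess acid protonates the 6α-alkoxide at once, regenerating the catalyst and suppressing acyl shift.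

Step 5
Reactants: 6 the 1β-benzoyloxy-6α-alcohol
Product: 7 (1S,4S,5R)-3-bromo-4,5-(isopropylidenedioxy)-6-oxocyclohex-2-en-1-yl benzoate
Conditions: Dess–Martin periodinane (1.3 equiv), CH2Cl2, 0 °C → rt; cold neutral work-up, used at once
Reagents that add atoms: none
Why: Dess–Martin oxidation runs under neutral to faintly acidic conditions, so the hindered 6α-carbinol becomes the ketone without the base that would enolise C1–H or C5–H and start loss of O4; the C6 stereocentre is erased on purpose while C1, C4 and C5 stay intact.

Step 6
Reactants: 7 the C6 ketone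
Product: 8 (1S,4S,5S)-3-bromo-4,5-(isopropylidenedioxy)-6-methylidenecyclohex-2-en-1-yl benzoate
Conditions: Cp2Ti(μ-Cl)(μ-CH2)AlMe2 (1.1 equiv, toluene solution), pyridine (0.1 equiv), THF, −40 → 0 °C; Na2SO4·10H2O quench
Reagents that add atoms: Cp2Ti(μ-Cl)(μ-CH2)AlMe2, C[Al-]1(C)C[Ti]([Cl+]1)(C1C=CC=C1)C1C=CC=C1
Why: In the Tebbe methylenation the non-basic methylidene Cp2Ti=CH2 released by pyridine reacts with the ketone by [2+2] cycloaddition and cycloreversion much faster than with a benzoate at low temperature, so C6=C7 should form without epimerisation at C1 or C5, which is why this reagent class is preferred for β-alkoxy cyclohexanones that eliminate under Wittig conditions.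

Step 7
Reactants: 8 the exocyclic alkene
Product: 9 (1S,4S,5R,6R)-3-bromo-6-hydroxy-6-(hydroxymethyl)-4,5-(isopropylidenedioxy)cyclohex-2-en-1-yl benzoate (6α-OH, C7 β)
Conditions: OsO4 (3 mol %), NMO (1.5 equiv), acetone–H2O, 0 °C → rt; NaHSO3 quench
Reagents that add atoms: osmium tetroxide, O=[Os](=O)(=O)=O; N-methylmorpholine N-oxide, C[N+]1([O-])CCOCC1; water, O
Why: In the Upjohn dihydroxylation OsO4 adds suprafacially to the 1,1-disubstituted C6=C7 alkene, ignores the bromine-deactivated C2=C3, and approaches from the α face, anti to the two allylic C–O bonds at C1 and C5 and away from the dioxolane, so O6 ends α and C7 is pushed β, which sets C6.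

Step 8
Reactants: 9 the bromo diol
Product: 10 (1S,4R,5R,6R)-6-hydroxy-6-(hydroxymethyl)-4,5-(isopropylidenedioxy)cyclohex-2-en-1-yl benzoate
Conditions: Bu3SnH (1.5 equiv), AIBN (0.1 equiv), degassed toluene, 80 °C; KF work-up
Reagents that add atoms: none
Why: In this radical-chain hydrodebromination Bu3Sn• abstracts the vinylic bromine and the sp2 radical at C3 is quenched by Bu3SnH faster than it can rearrange, under neutral conditions that leave benzoate, acetonide and free diol alone and touch no stereocentre, as is routine for bromoconduritol acetonides.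

Step 9
Reactants: 10 the debrominated acetonide diol
Product: 11 (1S,4R,5R,6S)-4,5,6-trihydroxy-6-(hydroxymethyl)cyclohex-2-en-1-yl benzoate
Conditions: TFA–H2O (9:1), CH2Cl2, 0 °C; evaporation with toluene
Reagents that add atoms: none
Why: Acid-catalysed acetal hydrolysis frees O4 and O5 with both ring C–O bonds intact, and cold aqueous TFA followed by evaporation avoids any basic work-up that could move the C1 benzoate to O7.

Step 10
Reactants: 11 the tetraol monobenzoate
Product: 12 (1S,4R,5R,6R)-5-O,7-O-(di-tert-butylsilanediyl)-4,5,6-trihydroxy-6-(hydroxymethyl)cyclohex-2-en-1-yl benzoate (six-membered O5–Si–O7 ring cis-fused on the β face; 4β-OH and 6α-OH free)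
Conditions: t-Bu2Si(OTf)2 (1.05 equiv), pyridine, −30 → 0 °C
Reagents that add atoms: di-tert-butylsilyl bis(trifluoromethanesulfonate), CC(C)(C)[Si](OS(=O)(=O)C(F)(F)F)(OS(=O)(=O)C(F)(F)F)C(C)(C)C
Why: In this cyclic silylene protection of a 1,3-diol the primary O7 is silylated first and the second Si–O bond closes onto the cis-disposed O5 to give the six-membered 1,3,2-dioxasilinane rather than a strained five-membered ring to O6 or across O4/O5, the same preference that gives 4,6-O-silylene derivatives from unprotected galactopyranosides.

Step 11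
Reactants: 12 the 5,7-O-silylene diol; 13 benzoyl chloride
Product: 14 (1S,4R,5R,6R)-5-O,7-O-(di-tert-butylsilanediyl)-5,6-dihydroxy-6-(hydroxymethyl)cyclohex-2-ene-1,4-diyl dibenzoate
Conditions: BzCl (1.5 equiv), pyridine, DMAP (0.1 equiv), CH2Cl2, 0 °C → rt
Reagents that add atoms: benzoyl chloride (13), O=C(Cl)c1ccccc1
Why: DMAP-catalysed acylation can only take the secondary allylic O4–H, because O5 and O7 are tied up in the silylene and the tertiary O6–H is inert under these conditions, and the C4–O bond made by the enzyme is kept, so configuration is retained.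

Step 12
Reactants: 14 the silylene dibenzoate
Product: 15 (1S,4R,5R,6S)-5,6-dihydroxy-6-(hydroxymethyl)cyclohex-2-ene-1,4-diyl dibenzoate (target)
Conditions: HF·pyridine, pyridine, THF, 0 °C → rt (plastic vessel)
Reagents that add atoms: none
Why: Fluoride-induced Si–O cleavage with buffered HF·pyridine is the standard removal of a di-tert-butylsilylene from benzoylated polyols, and its weakly acidic medium frees O5 and O7 without the alkoxide formation that would trigger O4→O5 or O1→O7 benzoyl migration.

**Compound list**
1 | bromobenzene | Brc1ccccc1 | starting material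
2 | (1S,2S)-3-bromocyclohexa-3,5-diene-1,2-diol | BrC1=CC=C[C@H](O)[C@@H]1O | intermediate
3 | (3aS,7aS)-4-bromo-2,2-dimethyl-3a,7a-dihydro-1,3-benzodioxole | BrC1=CC=C[C@@H]2OC(C)(C)O[C@H]12 | intermediate
4 | (3aS,5aR,6aR,6bS)-4-bromo-2,2-dimethyl-3a,5a,6a,6b-tetrahydrooxireno[2,3-e][1,3]benzodioxole | BrC1=C[C@H]2O[C@H]2[C@@H]3OC(C)(C)O[C@H]13 | intermediate
5 | benzoic acid | O=C(O)c1ccccc1 | starting material
6 | (1S,4S,5S,6R)-3-bromo-6-hydroxy-4,5-(isopropylidenedioxy)cyclohex-2-en-1-yl benzoate | O=C(O[C@H]1C=C(Br)[C@H]2OC(C)(C)O[C@H]2[C@@H]1O)c1ccccc1 | intermediate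
7 | (1S,4S,5R)-3-bromo-4,5-(isopropylidenedioxy)-6-oxocyclohex-2-en-1-yl benzoate | O=C(O[C@H]1C=C(Br)[C@H]2OC(C)(C)O[C@H]2C1=O)c1ccccc1 | intermediate
8 | (1S,4S,5S)-3-bromo-4,5-(isopropylidenedioxy)-6-methylidenecyclohex-2-en-1-yl benzoate | O=C(O[C@H]1C=C(Br)[C@H]2OC(C)(C)O[C@H]2C1=C)c1ccccc1 | intermediate
9 | (1S,4S,5R,6R)-3-bromo-6-hydroxy-6-(hydroxymethyl)-4,5-(isopropylidenedioxy)cyclohex-2-en-1-yl benzoate | O=C(O[C@H]1C=C(Br)[C@H]2OC(C)(C)O[C@H]2[C@@]1(O)CO)c1ccccc1 | intermediate
10 | (1S,4R,5R,6R)-6-hydroxy-6-(hydroxymethyl)-4,5-(isopropylidenedioxy)cyclohex-2-en-1-yl benzoate | O=C(O[C@H]1C=C[C@H]2OC(C)(C)O[C@H]2[C@@]1(O)CO)c1ccccc1 | intermediate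
11 | (1S,4R,5R,6S)-4,5,6-trihydroxy-6-(hydroxymethyl)cyclohex-2-en-1-yl benzoate | O=C(O[C@H]1C=C[C@@H](O)[C@@H](O)[C@@]1(O)CO)c1ccccc1 | intermediate
12 | (1S,4R,5R,6R)-5-O,7-O-(di-tert-butylsilanediyl)-4,5,6-trihydroxy-6-(hydroxymethyl)cyclohex-2-en-1-yl benzoate | O=C(O[C@H]1C=C[C@@H](O)[C@H]2O[Si](C(C)(C)C)(C(C)(C)C)OC[C@@]12O)c1ccccc1 | intermediate
13 | benzoyl chloride | O=C(Cl)c1ccccc1 | starting material
14 | (1S,4R,5R,6R)-5-O,7-O-(di-tert-butylsilanediyl)-5,6-dihydroxy-6-(hydroxymethyl)cyclohex-2-ene-1,4-diyl dibenzoate | O=C(O[C@H]1C=C[C@@H](OC(=O)c3ccccc3)[C@H]2O[Si](C(C)(C)C)(C(C)(C)C)OC[C@@]12O)c1ccccc1 | intermediate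
15 | (1S,4R,5R,6S)-5,6-dihydroxy-6-(hydroxymethyl)cyclohex-2-ene-1,4-diyl dibenzoate | O=C(O[C@H]1C=C[C@@H](OC(=O)c2ccccc2)[C@@H](O)[C@@]1(O)CO)c1ccccc1 | target

Total step count: 12. Longest linear sequence: 12 steps (1 → 15).

**Steps most likely to fail**

**Step 6 (together with the handling of ketone 7).** The aluminium by-product may promote enolisation towards C1 or C5, followed by loss of O4 and aromatisation. The titanium methylidene may also attack the benzoate carbonyl. The fallback is a Peterson olefination that sets out from 7. Me3SiCH2MgCl premixed with anhydrous CeCl3 (THF, −78 °C, AcOH quench) is fast, non-basic and ketone-selective. It should add from the open α face to give the 6β-hydroxy-6α-[(trimethylsilyl)methyl] adduct F1. Acid-induced anti elimination (cat. H2SO4, THF, 0 °C) then removes the silanol and returns to the route at 8. The configuration at C6 of the adduct is of no consequence.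

**Step 10.** Ring closure of the silyl bis-triflate may show poor site selectivity, closing a five-membered ring across O6/O7 or O4/O5 or silylating intermolecularly. The fallback abandons the bridge and sets out from 11. t-BuPh2SiCl and imidazole (DMF, 0 °C) should take only the primary O7 and give the 7-O-(tert-butyldiphenylsilyl) triol F2. O4 is then distinguished from O5 by sterics, since O5 sits next to the fully substituted C6. One equivalent of 13 in pyridine–CH2Cl2 at −40 °C should therefore give the 4-O-benzoyl-7-O-(tert-butyldiphenylsilyl) diol F3. HF·pyridine in THF removes the silyl ether, and the fallback comes back to the route at 15.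

**Step 4.** The opening may be sluggish. At the temperature then needed, the benzoyl group may shift from O1 to O6, or the base may isomerise the vinyl oxirane. The fallback replaces steps 3 and 4 and sets out from 3. Upjohn dihydroxylation (OsO4 cat., NMO, acetone–H2O) of C6=C1 from the α face should give the 1α,6α-diol F4. A Mitsunobu reaction with 5 (PPh3, DIAD, toluene, 0 °C) then activates the allylic O1–H and displaces it with inversion, which returns to the route at 6. A cis diol cannot close to an epoxide, so the usual side path of Mitsunobu reactions on diols is not open.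

**Further compounds**
F1 | step 6 | 3-bromo-6β-hydroxy-4β,5β-(isopropylidenedioxy)-6α-[(trimethylsilyl)methyl]cyclohex-2-en-1β-yl benzoate | O=C(O[C@H]1C=C(Br)[C@H]2OC(C)(C)O[C@H]2[C@]1(O)C[Si](C)(C)C)c1ccccc1
F2 | step 10 | (1S,4R,5R,6S)-6-{[(tert-butyldiphenylsilyl)oxy]methyl}-4,5,6-trihydroxycyclohex-2-en-1-yl benzoate | O=C(O[C@H]1C=C[C@@H](O)[C@@H](O)[C@@]1(O)CO[Si](c2ccccc2)(c2ccccc2)C(C)(C)C)c1ccccc1
F3 | step 10 | (1S,4R,5R,6S)-6-{[(tert-butyldiphenylsilyl)oxy]methyl}-5,6-dihydroxycyclohex-2-ene-1,4-diyl dibenzoate | O=C(O[C@H]1C=C[C@@H](OC(=O)c2ccccc2)[C@@H](O)[C@@]1(O)CO[Si](c2ccccc2)(c2ccccc2)C(C)(C)C)c1ccccc1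
F4 | step 4 | (1R,4S,5S,6R)-3-bromo-4,5-(isopropylidenedioxy)cyclohex-2-ene-1,6-diol | O[C@@H]1C=C(Br)[C@H]2OC(C)(C)O[C@H]2[C@@H]1O
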